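**Retrosynthetic overview**
- Ring numbering is C1 (OMe), C2 (=CH), C3 (=C carrying C7H2OBz), C4 (OH), C5 (OBz), C6 (OH). The strategy rests on the trans C1–OMe/C6–OH pair beside the C2=C3 alkene of the cyclohexene ring. That pair is the footprint of an SN2' opening by methanol of a C3–O–C6 ether bridge in a 7-oxabicyclo[2.2.1]heptene.
- Without C7 and the C4 configuration, that bicycle is mirror-symmetric. It is the endo Diels–Alder adduct of furan (C1, C2, C3, C6, O6) and vinylene carbonate (C4, C5, O4, O5), so one chiral catalyst can set the absolute configuration while the bridge is cut.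
- Late disconnections are O6–Si, C4–H (Luche reduction of a C4 ketone), the benzoates on O5 and O7 (one operation), C3–C7 (Morita–Baylis–Hillman reaction with formaldehyde), and the C4 ketone itself. The ketone comes from allylic oxidation of the cis C4/C5 diol, which deletes the one carbinol that arrives wrongly configured.
- Ring order: the carbocycle, its temporary oxygen bridge and the fused carbonate ring all arise in step 1 (bonds C3–C4 and C5–C6). The bridge is cut in step 2, the carbonate ring is removed in step 4, and no further ring is made.

Key step: step 2

Face convention: β is the ring face that carries C1–OMe and α is the opposite face. CIP descriptors refer to the ring numbering above.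

Assumption: the sense of induction of the ferrocenyl ligand on this untested substrate cannot be derived safely. The antipode of PPF-P(t-Bu)2 that gives 5 rather than its mirror image is therefore fixed in a first run by Mosher ester analysis of the C6 hydroxyl, both antipodes being commercial.

Step 1
Reactants: 1 furan; 2 vinylene carbonate
Product: 3 meso endo-5,6-carbonyldioxy-7-oxabicyclo[2.2.1]hept-2-ene (both carbonate oxygens on the face opposite the oxygen bridge)
Conditions: furan (excess, neat), BHT (trace), sealed steel vessel, 120–125 °C; exo isomer removed by chromatography/crystallisation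
Reagents that add atoms: none
Why: Thermal Diels–Alder cycloaddition forms C3–C4 and C5–C6 suprafacially, so both carbonate C–O bonds are cis and each adduct is meso; separating off the exo isomer leaves the endo adduct, which places O5 trans to the bridge oxygen that becomes the C6 hydroxyl.

Step 2
Reactants: 3 meso endo adduct; 4 methanol
Product: 5 (1S,4R,5S,6R)-6-hydroxy-1-methoxycyclohex-2-ene-4,5-diyl carbonate (1-O-methyl conduritol F 4,5-carbonate; OMe/O4/O5 β, 6-OH α)
Conditions: [Rh(cod)Cl]2 (2.5 mol %), PPF-P(t-Bu)2 = 1-[2-(diphenylphosphino)ferrocenyl]ethyl-di-tert-butylphosphine (6 mol %, antipode as in the assumption), Bu4NI (15 mol %), MeOH/THF 1:1, 65–80 °C, sealed tube, Ar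
Reagents that add atoms: methanol (4), CO
Why: Proposed new method: the iodide-bearing monovalent rhodium–Josiphos complex is expected to coordinate 3 on its exo face through the alkene and the bridge oxygen, to insert with retention into one bridgehead C–O bond (C3–O) and so give a trivalent rhodium species that is an allyl over C1–C3 and an alkoxide at O6; methanol then protonates O6 and adds to C1 from the side turned away from the metal, which creates the C1–OMe bond, shifts the alkene from C1=C2 to C2=C3 and regenerates the catalyst. The nearest known reaction type is the rhodium-catalysed asymmetric ring opening of oxabenzonorbornadienes with alcohols (trans-2-alkoxy-1,2-dihydronaphthalen-1-ols) together with its halide-tuned extension to 5,6-disubstituted 7-oxanorbornenes with phenols, amines and related heteroatom nucleophiles, whereas a 5,6-dioxygenated 7-oxanorbornene paired with an aliphatic alcohol is untested. No ring is closed, since the oxygen-bridged bicycle unfolds to a cyclohexene still cis-fused to the carbonate ring, and the strain released pays for the step. C1 is the only new stereocentre and is set trans to the C6 hydroxyl by the sequence exo insertion/anti attack, while C4, C5 and C6 keep the relative configuration of the endo adduct and receive their absolute configuration from the ligand pocket, which must distinguish the enantiotopic C3–O and C6–O bonds. Besides this enantiotopic selection the step needs attack at the allyl terminus next to the carbinol (1,2- and not 1,4-product) and an intact carbonate, which the mirror symmetry of 3, the planar carbonate that no longer screens C1 after the bicycle has opened and the base-free medium should provide. The retarding inductive pull of O4 and O5 on the insertion is answered by the more reactive iodide catalyst and by heating.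

Step 3
Reactants: 5 methoxy alcohol carbonate
Product: 6 (1S,4R,5R,6R)-6-(tert-butyldimethylsilyloxy)-1-methoxycyclohex-2-ene-4,5-diyl carbonate
Conditions: TBSOTf, 2,6-lutidine, CH2Cl2, 0 °C
Reagents that add atoms: TBSOTf, CC(C)(C)[Si](C)(C)OS(=O)(=O)C(F)(F)F
Why: Silyl triflate silylation of the only free hydroxyl under a hindered, non-nucleophilic base leaves the carbonate, the allylic ether and all four stereocentres untouched and masks O6 for the rest of the route.

Step 4
Reactants: 6 silyl ether carbonate
Product: 7 (1S,4R,5R,6S)-6-(tert-butyldimethylsilyloxy)-1-methoxycyclohex-2-ene-4,5-diol (4-OH and 5-OH cis, both β)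
Conditions: K2CO3 (0.2 equiv), MeOH, 0 °C, short contact; aq. NH4Cl quench
Reagents that add atoms: none
Why: Base-catalysed transesterification (methanolysis) of the strained five-membered carbonate is fast at 0 °C, so a short contact time and a buffered quench should release the cis C4/C5 diol before the silyl group can wander from O6 to O5; no stereocentre is touched.

Step 5
Reactants: 7 cis diol
Product: 8 (4S,5S,6S)-5-(tert-butyldimethylsilyloxy)-6-hydroxy-4-methoxycyclohex-2-en-1-one (ketone at route C4; route C1/C6/C5 = enone C4/C5/C6)
Conditions: activated MnO2 (excess), CH2Cl2, rt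
Reagents that add atoms: none
Why: MnO2 oxidises allylic carbinols far faster than saturated ones, so only C4–OH is taken to the ketone under neutral heterogeneous conditions, which deliberately deletes the wrongly configured C4 centre while C1, C5 and C6 stay as they are.

Step 6
Reactants: 8 enone; 9 formaldehyde (as formalin)
Product: 10 (4S,5S,6S)-5-(tert-butyldimethylsilyloxy)-6-hydroxy-2-(hydroxymethyl)-4-methoxycyclohex-2-en-1-one
Conditions: 37 % aq. HCHO, DMAP (0.3 equiv), THF/H2O, rt
Reagents that add atoms: formaldehyde (9), C=O
Why: Morita–Baylis–Hillman reaction: DMAP adds to C2, the resulting enolate attacks formaldehyde through C3 and loss of DMAP restores the enone, a sequence well used for α-hydroxymethylation of oxygenated cyclohexenones; no stereocentre is made, no ester is yet present to be cleaved or displaced, and C5 already holds its favoured pseudoequatorial configuration.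

Step 7
Reactants: 10 hydroxymethyl enone; 11 benzoyl chloride (two equivalents)
Product: 13 [(3S,4R,5S)-5-benzoyloxy-4-(tert-butyldimethylsilyloxy)-3-methoxy-6-oxocyclohex-1-en-1-yl]methyl benzoate (enone dibenzoate), via primary monobenzoate 12 (not isolated)
Conditions: BzCl (2.4 equiv), pyridine, CH2Cl2, 0 °C
Reagents that add atoms: benzoyl chloride (11), O=C(Cl)c1ccccc1
Why: Pyridine-mediated acylation of the two free hydroxyls (primary O7 first, then the α-keto O5) installs both ester groups of the target in one operation, the silyl ether keeping O6 out of play and the low temperature suppressing β-elimination; no stereocentre changes.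

Step 8
Reactants: 13 enone dibenzoate
Product: 14 (1S,4S,5R,6R)-configured 6-O-tert-butyldimethylsilyl ether of the target (4-OH α, trans to 5-OBz β)
Conditions: NaBH4, CeCl3·7H2O, MeOH, −78 °C; AcOH quench at −78 °C
Reagents that add atoms: none
Why: Luche reduction delivers hydride 1,2 to the cerium-activated enone, and in the half-chair with the C1, C5 and C6 substituents pseudoequatorial the small reagent attacks C4 pseudoaxially from the β face (anti to the axial C5–H), giving the pseudoequatorial α-hydroxyl trans to the C5 benzoate, as is usual for all-trans 4,5,6-trioxygenated cyclohexenones; low temperature and an acidic quench curb acyl migration.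

Step 9
Reactants: 14 silyl ether of the target
Product: 15 [(3S,4R,5R,6S)-5-benzoyloxy-4,6-dihydroxy-3-methoxycyclohex-1-en-1-yl]methyl benzoate (target CNP0349013.8)
Conditions: HF·pyridine, pyridine, THF, 0 °C to rt, polyethylene vessel
Reagents that add atoms: none
Why: Fluoride-driven cleavage of the Si–O bond in a buffered acidic medium generates no alkoxide, so the C5 benzoate should stay between the two free hydroxyls at C4 and C6 and the allylic ester and ether survive; no stereocentre is affected.

**Compound list**
1 | furan | c1ccoc1 | starting material
2 | vinylene carbonate | O=C1OC=CO1 | starting material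
3 | meso endo-5,6-carbonyldioxy-7-oxabicyclo[2.2.1]hept-2-ene | C1=C[C@H]2[C@H]3OC(=O)O[C@H]3[C@@H]1O2 | intermediate
4 | methanol | CO | starting material
5 | 1-O-methyl conduritol F 4,5-carbonate, (1S,4R,5S,6R) | CO[C@H]1C=C[C@H]2OC(=O)O[C@H]2[C@@H]1O | intermediate
6 | 6-O-TBS ether of 5, (1S,4R,5R,6R) | CO[C@H]1C=C[C@H]2OC(=O)O[C@H]2[C@@H]1O[Si](C)(C)C(C)(C)C | intermediate
7 | 6-O-TBS 1-O-methyl cis-4,5-diol, (1S,4R,5R,6S) | CO[C@H]1C=C[C@@H](O)[C@@H](O)[C@@H]1O[Si](C)(C)C(C)(C)C | intermediate
8 | C4 enone with free C5 hydroxyl, (1S,5S,6S) | CO[C@H]1C=CC(=O)[C@@H](O)[C@@H]1O[Si](C)(C)C(C)(C)C | intermediate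
9 | formaldehyde | C=O | starting material
10 | 3-hydroxymethyl enone, (1S,5S,6S) | CO[C@H]1C=C(CO)C(=O)[C@@H](O)[C@@H]1O[Si](C)(C)C(C)(C)C | intermediate
11 | benzoyl chloride | O=C(Cl)c1ccccc1 | starting material
12 | primary (O7) monobenzoate of 10 | CO[C@H]1C=C(COC(=O)c2ccccc2)C(=O)[C@@H](O)[C@@H]1O[Si](C)(C)C(C)(C)C | intermediate
13 | enone O5,O7-dibenzoate, (1S,5S,6R) | CO[C@H]1C=C(COC(=O)c2ccccc2)C(=O)[C@@H](OC(=O)c2ccccc2)[C@@H]1O[Si](C)(C)C(C)(C)C | intermediate
14 | 6-O-TBS ether of the target, (1S,4S,5R,6R) | CO[C@H]1C=C(COC(=O)c2ccccc2)[C@H](O)[C@@H](OC(=O)c2ccccc2)[C@@H]1O[Si](C)(C)C(C)(C)C | intermediate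
15 | target CNP0349013.8, (1S,4S,5R,6R) | CO[C@H]1C=C(COC(=O)c2ccccc2)[C@H](O)[C@@H](OC(=O)c2ccccc2)[C@@H]1O | target

Total step count: 9. Longest linear sequence: 9 steps (1 and 2 to 15).

**Steps most likely to fail**

**Step 2.**
- What may go wrong: insertion into the bridgehead C–O bond may be sluggish because O4 and O5 withdraw electron density. The allyl rhodium species may lose the neighbouring C4 oxygen and aromatise. The carbonate may be slowly methanolysed, or the two enantiotopic C–O bonds may be poorly distinguished.
- Fallback (known chemistry, chiral pool in place of desymmetrisation): it sets out from methanol 4, now used to open a vinyl epoxide, and comes back at diol 7.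
- The starting point is purchased (1S,2S)-3-bromocyclohexa-3,5-diene-1,2-diol F1. Its two carbinol carbons are already C4 and C5 with the configuration of 7, and its bromine sits on C3.
- 2,2-Dimethoxypropane and TsOH convert it into the bromodiene acetonide F2. mCPBA then epoxidises the bromine-free C1=C6 alkene on the face opposite the acetonide to give the vinyl epoxide F3.
- Methanol 4 over Al2O3 opens the epoxide at allylic C1 with inversion to give the trans bromo methoxy alcohol F4. Bu3SnH/AIBN removes the vinylic bromine to give the methoxy alcohol acetonide F5.
- TBSOTf/2,6-lutidine gives the silyl ether acetonide F6, and aqueous acetic acid cleaves the acetonide to 7.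

**Step 6.**
- What may go wrong: the amine catalyst may add slowly to C2, which is flanked by the methoxy-bearing C1. Enolisation at C5 may compete, with loss of the C6 silyloxy group and aromatisation.
- Fallback (cross-coupling in place of organocatalysis): it sets out from enone 8 and comes back at 10.
- Brief treatment with I2 and pyridine in CH2Cl2 at 0 °C gives the 3-iodo enone F7.
- Stille coupling with (tributylstannyl)methanol under Pd(PPh3)4 (zerovalent palladium) in dioxane at 80 °C installs C7 as the free hydroxymethyl group of 10.

**Step 8.**
- What may go wrong: the benzoyl group may migrate from O5 to the nascent C4 alkoxide. Conjugate hydride addition may expel the allylic O7 benzoate. To a lesser degree, facial selectivity may be poor.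
- Fallback (reduction moved ahead of esterification, with a temporary O4/O7 tether): it sets out from 10 and comes back at 14.
- Luche reduction of the ester-free 10 gives the 4,5,7-triol F8. 2,2-Dimethoxypropane/PPTS ties O4 and O7 into a six-membered ring, the trans 4,5-pair being unfit for a five-membered acetal, and gives the 4,7-O-isopropylidene acetal F9.
- Benzoyl chloride 11 in pyridine esterifies the only free hydroxyl to give the 5-benzoate acetal F10. Aqueous acetic acid releases the 4,7-diol 5-benzoate F11.
- One equivalent of 11 with 2,4,6-collidine in CH2Cl2 at −40 °C acylates the primary O7 selectively to give 14.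

**Further compounds**
F1 | step 2 | (1S,2S)-3-bromocyclohexa-3,5-diene-1,2-diol (purchased) | BrC1=CC=C[C@H](O)[C@@H]1O
F2 | step 2 | bromodiene acetonide | BrC1=CC=C[C@@H]2OC(C)(C)O[C@H]12
F3 | step 2 | vinyl epoxide (epoxide α at C1/C6, acetonide β) | BrC1=C[C@H]2O[C@H]2[C@@H]2OC(C)(C)O[C@H]12
F4 | step 2 | trans bromo methoxy alcohol (3-bromo, 1β-OMe, 6α-OH, 4,5-acetonide) | CO[C@H]1C=C(Br)[C@H]2OC(C)(C)O[C@H]2[C@@H]1O
F5 | step 2 | methoxy alcohol acetonide | CO[C@H]1C=C[C@H]2OC(C)(C)O[C@H]2[C@@H]1O
F6 | step 2 | silyl ether acetonide | CO[C@H]1C=C[C@H]2OC(C)(C)O[C@H]2[C@@H]1O[Si](C)(C)C(C)(C)C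
F7 | step 6 | 3-iodo enone | CO[C@H]1C=C(I)C(=O)[C@@H](O)[C@@H]1O[Si](C)(C)C(C)(C)C
F8 | step 8 | 4,5,7-triol (4α-OH) | CO[C@H]1C=C(CO)[C@H](O)[C@@H](O)[C@@H]1O[Si](C)(C)C(C)(C)C
F9 | step 8 | 4,7-O-isopropylidene acetal | CO[C@H]1C=C2COC(C)(C)O[C@@H]2[C@@H](O)[C@@H]1O[Si](C)(C)C(C)(C)C
F10 | step 8 | 5-benzoate acetal | CO[C@H]1C=C2COC(C)(C)O[C@@H]2[C@@H](OC(=O)c2ccccc2)[C@@H]1O[Si](C)(C)C(C)(C)C
F11 | step 8 | 4,7-diol 5-benzoate | CO[C@H]1C=C(CO)[C@H](O)[C@@H](OC(=O)c2ccccc2)[C@@H]1O[Si](C)(C)C(C)(C)C
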